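(The readings come from a simulation for substances that don't exist; scatter was added.)

**The reading time.** Start from 2.0 h and ask how many halvings of L fit into it. Your hunch leans on the late pace of the runs in points per minute; carry that pace as a fraction instead.

| flask | L | remark | time |
|---|---|---|---|
| beta | 6.2 mM | run made earlier |  |
| gamma | 18 mM | run made earlier |  |
| epsilon | 45 mM | run made earlier |  |
| south-west | 10 mM |  | 2.0 h |
| north-east | 60 mM |  | 2.0 h |
| west | 5.0 mM |  | 2.0 h |
| south | 6.0 mM |  | 2.0 h |
| east | 20 mM |  | 2.0 h |

| run | time / min | G / % | L / % |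
|---|---|---|---|
| beta | 5.00 | 0 | 101.4 |
| beta | 10.0 | 2.0 | 100.4 |
| beta | 15.0 | 0.4 | 99.4 |
| beta | 30.0 | 2.5 | 98.9 |
| beta | 60.0 | 2.7 | 93.5 |
| gamma | 5.00 | 0.7 | 101.0 |
| gamma | 15.0 | 0.9 | 96.6 |
| gamma | 30.0 | 4.8 | 94.6 |
| gamma | 40.0 | 9.5 | 87.4 |
| gamma | 60.0 | 14.8 | 81.7 |
| epsilon | 5.00 | 0 | 99.1 |
| epsilon | 15.0 | 1.8 | 95.8 |
| epsilon | 30.0 | 11.4 | 87.8 |
| epsilon | 40.0 | 13.8 | 83.7 |
| epsilon | 60.0 | 21.9 | 77.2 |

(each reading ± 1 percentage point)

* ranking by amount of G, in percent of the L charged, from high to low, at 2.0 h (south-west / north-east / west / south / east)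
* the amount of G, in percent of the L charged of the flask you put first, at 2.0 h
* the amount of G, in percent of the L charged of the flask you put last, at 2.0 h

- what was read earlier has a scatter of 1 percentage point, one standard deviation
- a reading or a percentage of G counts all its forms, free or not

**The half-life.** Take the epsilon run: between 30.0 min and 60.0 min, L falls from 87.8% to 77.2%, which reads as 2.69 h. Call this the running half-life of L: the time in which L halves at the fractional pace of a flask already under way. The gamma run, at a charge of 18 mM against 45 mM, reads 2.36 h, close given a scatter of 1 percentage point. So treat L as a pseudo-first-order decay once it is running.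

**My reckoning.** Less than one half-life fits into the time. Apply it to north-east: assume that this flask stands at the epsilon reading at 60.0 min, and run the remaining hour, which leaves 59.7% of L, so, counting the L lost as G, I commit to 40.3% of G. Rank the flasks by charge, because G at 60.0 min is higher in epsilon than in gamma. For west, charged with 5.0 mM, take the beta reading of 2.7% at a charge of 6.2 mM, and, as a guess for a curve that starts late, multiply it by 3: 8.10%.

**The forecast.** It gives north-east > east > south-west > south > west, with 46% and 5%, “with slowing as L is consumed”, though its top is what a straight line through the last two epsilon readings gives.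

**The result.** The flasks give north-east > east > south-west > south > west, with 40.6% and 7.10%; north-east keeps 57% of its L, against my 59.7%.

    L + G → 2 G (k = 0.130 L mol⁻¹ s⁻¹)
    L → G (k = 5.20 × 10⁻⁶ s⁻¹)
    J ⇌ G, rate k3*(cs3 - [G]) while solid is left; crystals form when [G] > cs3 (solubility = 0.560 mM, k = 0.210 s⁻¹)
    G ⇌ E (K = 2.80, k = 6.30 × 10⁻⁴ s⁻¹)

**At rest?** No: north-east still holds 57.3% of L at 2.00 h. Leave it for 20.0 h, which is 7.43 running half-lives and leaves 0.578% of L by the count. North-east then stands at 0.358% of L, and G has climbed to 97.0%, with J, at 96.1%, counted in it. Apply the same count to west, a second flask, charged with 5.0 mM against 60 mM: it again leaves 0.578% of L. West at 20.0 h holds 0.555% of L, 68.1% of G and 31.4% of E.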